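**Retrosynthetic overview**
1. Target ⇐ the C3 CH2OH is unmasked last from a CH2–Bpin group (C–B oxidation); boron serves as the latent hydroxyl, so no protecting groups are needed.
2. C4–aroyl bond ⇐ nickel-catalysed reductive acylation of a 4-iodo-oxolane with 3,4,5-trimethoxybenzoyl chloride; C4 ends trans to its neighbours, which is also its thermodynamic position.
3. Key ring-forming bond O1–C5 ⇐ 5-endo iodoetherification of a syn homoallylic alcohol. The oxolane is the only ring made; it closes with retention at C2 and C3, so syn becomes 2,3-cis.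
4. C2–C3 bond and both fixed stereocentres ⇐ enantioselective (Z)-allylboration of 3,4-dimethoxybenzaldehyde with (Z)-1,4-diborylbut-2-ene (new catalytic variant), the latter from butadiene and bis(pinacolato)diboron.

Assumption: TRIP is taken to show the facial sense established for allyl- and crotyl-pinacolboronates with aryl aldehydes ((R)-acid gives re-face attack), so the (S)-acid is specified; if the sense is reversed for this bis(boronate), the (R)-acid is used.

Conventions: Bpin = 4,4,5,5-tetramethyl-1,3,2-dioxaborolan-2-yl. Ring atoms are O1, C2 (aryl), C3, C4, C5 throughout. The target is (2S,3S,4R): 2,3-cis, 3,4-trans.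

**Step 1**
Reactants: 1 buta-1,3-diene; 2 bis(pinacolato)diboron
Product: 3 (Z)-1,4-bis(4,4,5,5-tetramethyl-1,3,2-dioxaborolan-2-yl)but-2-ene
Conditions: Pt(PPh3)4 (3 mol %), toluene, 80 °C, sealed vessel, 16 h
Reagents that add atoms: none
Why: Platinum-catalysed 1,4-diboration of a 1,3-diene (B–B oxidative addition to zerovalent platinum, insertion of s-cis butadiene to a π-allyl(boryl)platinum, reductive elimination) gives the (Z)-alkene; no stereocentre is formed.

**Step 2**
Reactants: 3 (Z)-1,4-bis(Bpin)but-2-ene (1.2 equiv); 4 3,4-dimethoxybenzaldehyde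
Product: 6 (1S,2R)-1-(3,4-dimethoxyphenyl)-2-[(4,4,5,5-tetramethyl-1,3,2-dioxaborolan-2-yl)methyl]but-3-en-1-ol (syn), via O-pinacolboryl borate ester 5 (not isolated)
Conditions: (S)-TRIP [(S)-3,3'-bis(2,4,6-triisopropylphenyl)-1,1'-binaphthyl-2,2'-diyl hydrogen phosphate] (10 mol %), 4 Å MS, toluene, −30 → 0 °C; aq NaHCO3 work-up
Reagents that add atoms: none
Why: Proposed new method: chiral-phosphoric-acid-catalysed allylboration (closest known reaction: TRIP-catalysed allyl- and crotylboration of aryl aldehydes with pinacol boronates) extended to a γ-(borylmethyl) (Z)-allylboronate, in which the acid hydrogen-bonds the pseudo-axial pinacol oxygen of the reacting boron while its P=O holds the formyl hydrogen, the closed chair transition state puts the (Z)-γ-CH2Bpin group axial (syn, C2 = R), the catalyst pocket exposes the aldehyde si face (C1 = S), and the second boron is no longer allylic after transfer, so it survives as a latent CH2OH.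

**Step 3**
Reactants: 6 (1S,2R)-syn homoallylic alcohol
Product: 7 2-{[(2S,3S,4R)-2-(3,4-dimethoxyphenyl)-4-iodooxolan-3-yl]methyl}-4,4,5,5-tetramethyl-1,3,2-dioxaborolane (2,3-cis; iodine mainly trans to CH2Bpin, and the C4 epimer is equally usable)
Conditions: I2 (3 equiv), NaHCO3 (3 equiv), dry MeCN, 0 °C, dark
Reagents that add atoms: iodine, [I][I]
Why: 5-endo-trig iodoetherification of a homoallylic alcohol: the benzylic hydroxyl opens the iodonium ion at the terminal carbon (the 4-exo alternative would give a strained oxetane), forming O1–C5 with retention at C2 and C3 so that syn becomes 2,3-cis, while iodine enters C4 anti to CH2Bpin at a centre that is reset in the next step.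

**Step 4**
Reactants: 7 4-iodo-oxolane; 8 3,4,5-trimethoxybenzoyl chloride (1.5 equiv)
Product: 9 [(3R,4R,5S)-5-(3,4-dimethoxyphenyl)-4-[(4,4,5,5-tetramethyl-1,3,2-dioxaborolan-2-yl)methyl]oxolan-3-yl](3,4,5-trimethoxyphenyl)methanone (aroyl trans to CH2Bpin and to the aryl group)
Conditions: NiCl2(CH3OCH2CH2OCH3) (10 mol %), 4,4'-di-tert-butyl-2,2'-bipyridine (12 mol %), Zn powder (3 equiv), MgCl2 (1 equiv), N,N-dimethylacetamide, 0 → 23 °C
Reagents that add atoms: none
Why: Nickel-catalysed reductive cross-electrophile acylation of a secondary alkyl iodide with an aroyl chloride: the planar C4 radical is captured by aroyl-nickel on the face opposite both the CH2Bpin and aryl groups and reductive elimination gives the ketone, so C4 is set trans, which is also the thermodynamic configuration of this sole epimerisable centre.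

**Step 5**
Reactants: 9 ketone boronate
Product: 11 [(3R,4S,5S)-5-(3,4-dimethoxyphenyl)-4-(hydroxymethyl)oxolan-3-yl](3,4,5-trimethoxyphenyl)methanone, the target, (2S,3S,4R) in O1/C2(aryl) numbering, via alkyl pinacol borate 10 (not isolated)
Conditions: NaBO3·4H2O (3 equiv), THF/H2O 1:1, 0 → 23 °C, 2 h
Reagents that add atoms: sodium perborate tetrahydrate, [Na+].[Na+].O[B-]1(O)OO[B-](O)(O)OO1 (hydrate water omitted)
Why: Perborate oxidation of an alkyl pinacol boronate (1,2-shift of the CH2 group from boron to peroxide oxygen, then hydrolysis of the borate) unmasks the primary alcohol without touching the aryl ketone; no stereocentre changes (the C3 descriptor changes only through CIP priorities).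

**Compound list**
1 | buta-1,3-diene | C=CC=C | starting material
2 | bis(pinacolato)diboron | CC1(C)OB(OC1(C)C)B1OC(C)(C)C(C)(C)O1 | starting material
3 | (Z)-1,4-bis(4,4,5,5-tetramethyl-1,3,2-dioxaborolan-2-yl)but-2-ene | CC1(C)OB(C/C=C\CB2OC(C)(C)C(C)(C)O2)OC1(C)C | intermediate
4 | 3,4-dimethoxybenzaldehyde | COc1ccc(C=O)cc1OC | starting material
5 | 2-{[(1S,2R)-1-(3,4-dimethoxyphenyl)-2-[(Bpin)methyl]but-3-en-1-yl]oxy}-4,4,5,5-tetramethyl-1,3,2-dioxaborolane | COc1ccc([C@@H](OB5OC(C)(C)C(C)(C)O5)[C@H](CB4OC(C)(C)C(C)(C)O4)C=C)cc1OC | intermediate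
6 | (1S,2R)-1-(3,4-dimethoxyphenyl)-2-[(Bpin)methyl]but-3-en-1-ol | COc1ccc([C@@H](O)[C@H](CB4OC(C)(C)C(C)(C)O4)C=C)cc1OC | intermediate
7 | 2-{[(2S,3S,4R)-2-(3,4-dimethoxyphenyl)-4-iodooxolan-3-yl]methyl}-4,4,5,5-tetramethyl-1,3,2-dioxaborolane | COc1ccc([C@H]2OC[C@H](I)[C@H]2CB4OC(C)(C)C(C)(C)O4)cc1OC | intermediate
8 | 3,4,5-trimethoxybenzoyl chloride | COc1cc(C(Cl)=O)cc(OC)c1OC | starting material
9 | [(3R,4R,5S)-5-(3,4-dimethoxyphenyl)-4-[(Bpin)methyl]oxolan-3-yl](3,4,5-trimethoxyphenyl)methanone | COc1ccc([C@H]2OC[C@H](C(=O)c3cc(OC)c(OC)c(OC)c3)[C@H]2CB4OC(C)(C)C(C)(C)O4)cc1OC | intermediate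
10 | [(3R,4S,5S)-5-(3,4-dimethoxyphenyl)-4-{[(Bpin)oxy]methyl}oxolan-3-yl](3,4,5-trimethoxyphenyl)methanone | COc1ccc([C@H]2OC[C@H](C(=O)c3cc(OC)c(OC)c(OC)c3)[C@H]2COB4OC(C)(C)C(C)(C)O4)cc1OC | intermediate
11 | [(3R,4S,5S)-5-(3,4-dimethoxyphenyl)-4-(hydroxymethyl)oxolan-3-yl](3,4,5-trimethoxyphenyl)methanone | COc1ccc([C@H]2OC[C@H](C(=O)c3cc(OC)c(OC)c(OC)c3)[C@H]2CO)cc1OC | target

**Totals**
Total step count: 5. Longest linear sequence: 5 steps (1 → 3 → 6 → 7 → 9 → 11).

**Three steps most likely to fail**

Step 2 (the proposed new step). The bulky γ-CH2Bpin group and the electron-rich aldehyde may make the catalysed pathway slow or poorly enantioselective. The fallback uses known chemistry and sets out from 3 and 4. They are combined without catalyst (toluene, 40 °C); this thermal allylboration goes through the same closed chair and is syn-selective but racemic. Besides 5 and 6 it therefore gives their mirror images, the (1R,2S)-O-pinacolboryl borate ester F1 (not isolated) and, after hydrolysis, the (1R,2S)-alcohol F2. The racemic alcohol is resolved by preparative chromatography on a chiral stationary phase, and enantiopure 6 comes back to the route at step 3.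

Step 3. The monosubstituted alkene may react slowly, close 4-exo to an oxetane, or the dimethoxyarene may be iodinated. The fallback sets out from 6 and replaces the iodonium cyclisation by an epoxide-opening cyclisation:
- Hydroxyl-directed epoxidation (VO(acac)2, t-BuOOH, CH2Cl2) gives (1S,2S)-1-(3,4-dimethoxyphenyl)-2-[(2S)-oxiran-2-yl]-3-(Bpin)propan-1-ol F3; either epoxide epimer is usable.
- K2CO3 in MeOH at 50 °C lets the benzylic alkoxide open the terminal epoxide carbon, closing the oxolane to (3S,4R,5S)-5-(3,4-dimethoxyphenyl)-4-[(Bpin)methyl]oxolan-3-ol F4.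
- Appel iodination (PPh3, I2, imidazole, toluene; inversion) comes back to the route at 7.

Step 4. The alkylnickel intermediate may undergo β-alkoxy elimination or reduction, or the acid chloride may homocouple. The fallback sets out from 7 and assembles the acyl group from carbon monoxide instead: light-promoted carbonylative coupling with Pd(PPh3)4, CO (45 bar), 3,4,5-trimethoxyphenylboronic acid and K2CO3 in benzene/H2O, by way of an alkyl radical and an acylpalladium. It comes back directly at 9 and makes no new compound (F0). Any C4 epimer of 9 is converged by stirring with catalytic DBU.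

**Further compounds**
F1 | step 2 | 2-{[(1R,2S)-1-(3,4-dimethoxyphenyl)-2-[(Bpin)methyl]but-3-en-1-yl]oxy}-4,4,5,5-tetramethyl-1,3,2-dioxaborolane | COc1ccc([C@H](OB5OC(C)(C)C(C)(C)O5)[C@@H](CB4OC(C)(C)C(C)(C)O4)C=C)cc1OC
F2 | step 2 | (1R,2S)-1-(3,4-dimethoxyphenyl)-2-[(Bpin)methyl]but-3-en-1-ol | COc1ccc([C@H](O)[C@@H](CB4OC(C)(C)C(C)(C)O4)C=C)cc1OC
F3 | step 3 | (1S,2S)-1-(3,4-dimethoxyphenyl)-2-[(2S)-oxiran-2-yl]-3-(Bpin)propan-1-ol | COc1ccc([C@@H](O)[C@H](CB4OC(C)(C)C(C)(C)O4)[C@H]5CO5)cc1OC
F4 | step 3 | (3S,4R,5S)-5-(3,4-dimethoxyphenyl)-4-[(Bpin)methyl]oxolan-3-ol | COc1ccc([C@H]2OC[C@@H](O)[C@H]2CB4OC(C)(C)C(C)(C)O4)cc1OC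
F0 | step 4 | none | none
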